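**Retrosynthetic overview**
1. The last step frees the two tropolone O–H groups from a bis(ethyl ether). Before that, both dihydropyran rings are closed in one pot by making, in each half, the C4–C4a bond (pyran CH2 to seven-ring carbon) and the O1–C9a bond (pyran oxygen to seven-ring carbon).
2. This cuts the target into two molecules of 5-bromo-2,6-diethoxy-4-methyltropone and one molecule of the chain (3S,4E,6E,8R)-2-methyldeca-1,4,6,9-tetraene-3,8-diol. Ring order: the seven-membered ring first (one block, used twice), both pyran rings last.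
3. Enabling feature: in each cyclohepta[b]pyran, O1 sits on C9a, the carbon β to the carbonyl carbon C8 of the 7-alkoxytropone form (a vinylogous ester carbon, open to alkoxide addition–elimination). C4 sits on the neighbouring C4a, which is not electrophilic and is served by a C–Br bond and palladium. O1–C2–C3–C4 is the 1,3-hydroxyalkyl unit left by hydroboration of an allylic alcohol, and both halves carry the same tropolone joined through the same two atoms.
4. Tropone block: [5+2] cycloaddition of the allomaltol-derived 4-ethoxy-3-oxidopyrylium ylide with a push–pull ynoate, bromodecarboxylation, reductive opening of the oxa bridge, aromatising dehydration.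
5. Chain: two catalytic asymmetric alkynylations (methacrolein, acrolein), Cadiot–Chodkiewicz coupling, trans-reduction of the diyne. The methyl-bearing C3 centre is set in the key step by anti-selective hydroboration.

Key step: step 13

Remark: tropolone O–H/C=O tautomers interconvert rapidly, so the product of step 14 is the target whichever oxygen is drawn as carbonyl; allomaltol, ethoxyacetylene (hexane solution), methacrolein, acrolein and (trimethylsilyl)acetylene are taken as commercial; step 13 consumes two molecules of tropone 10 per molecule of chain 19, and the second molecule is entered on the line for reagents that add atoms.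

**Route**

Step 1
Reactants: 1 allomaltol (5-hydroxy-2-methyl-4H-pyran-4-one)
Product: 2 4-ethoxy-5-hydroxy-2-methylpyrylium trifluoromethanesulfonate
Conditions: EtOTf (1.2 equiv), CH2Cl2, 40 °C
Reagents that add atoms: ethyl trifluoromethanesulfonate, CCOS(=O)(=O)C(F)(F)F
Why: the hard alkyl triflate alkylates the carbonyl oxygen of the 4-pyranone (O-alkylation of a vinylogous ester) to give the aromatic 4-alkoxypyrylium salt, and ethyl is chosen so that every alkoxy group met later on the seven-membered ring is ethoxy and alkoxide exchange in step 13 changes nothing.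

Step 2
Reactants: 3 ethoxyacetylene (ethoxyethyne)
Product: 4 allyl 3-ethoxyprop-2-ynoate
Conditions: n-BuLi (1.05 equiv), THF, −78 °C; then allyl chloroformate, −78 °C to 0 °C
Reagents that add atoms: allyl chloroformate, C=CCOC(Cl)=O
Why: deprotonation of the terminal ynol ether and C-acylation of the lithium acetylide by a chloroformate is a standard ynoate synthesis, and the allyl ester can later be cleaved under neutral conditions.

Step 3
Reactants: 2 4-ethoxy-5-hydroxy-2-methylpyrylium trifluoromethanesulfonate; 4 allyl 3-ethoxyprop-2-ynoate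
Product: 6 allyl 3,7-diethoxy-5-methyl-2-oxo-8-oxabicyclo[3.2.1]octa-3,6-diene-6-carboxylate (racemic), via oxidopyrylium ylide 5 (not isolated)
Conditions: iPr2NEt (1.1 equiv), CH2Cl2, rt; then 4 (1.5 equiv), CHCl3, 80 °C, sealed tube
Reagents that add atoms: none
Why: deprotonation of 2 gives the 3-oxidopyrylium ylide (resting as its dimer), which adds thermally to the ynoate in a [5+2] dipolar cycloaddition as with simple propiolates, the nucleophilic ylide carbon next to the oxide bonding to the ethoxy-bearing β-carbon of the ynoate and the ester-bearing carbon to the methyl-bearing terminus, so that the ester stands on C6 and ethoxy on C7; the two bridgehead centres are fixed relative to each other by the bicycle, the material is racemic and both centres are erased in step 6.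

Step 4
Reactants: 6 allyl 3,7-diethoxy-5-methyl-2-oxo-8-oxabicyclo[3.2.1]octa-3,6-diene-6-carboxylate
Product: 7 3,7-diethoxy-5-methyl-2-oxo-8-oxabicyclo[3.2.1]octa-3,6-diene-6-carboxylic acid (racemic)
Conditions: Pd(PPh3)4 (5 mol%), morpholine (1.2 equiv), THF, rt; aq. NaHSO4 work-up
Reagents that add atoms: none
Why: zerovalent palladium ionises the allyl ester and morpholine takes up the π-allyl fragment (Tsuji–Trost deallylation), which frees the acid without acid or hydroxide and so spares both enol ethers and the oxa bridge.

Step 5
Reactants: 7 3,7-diethoxy-5-methyl-2-oxo-8-oxabicyclo[3.2.1]octa-3,6-diene-6-carboxylic acid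
Product: 8 6-bromo-3,7-diethoxy-5-methyl-8-oxabicyclo[3.2.1]octa-3,6-dien-2-one (racemic)
Conditions: NBS (1.05 equiv), LiOAc (0.1 equiv), MeCN/H2O, 0 °C to rt
Reagents that add atoms: N-bromosuccinimide, O=C1CCC(=O)N1Br
Why: Hunsdiecker-type bromodecarboxylation of a β-alkoxyacrylic acid, in which bromonium attack at C6 (the nucleophilic α-carbon of the push–pull alkene) gives an oxocarbenium ion at C7 that loses CO2, puts bromine exactly where the carboxyl stood and regenerates the enol ether.

Step 6
Reactants: 8 6-bromo-3,7-diethoxy-5-methyl-8-oxabicyclo[3.2.1]octa-3,6-dien-2-one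
Product: 10 5-bromo-2,6-diethoxy-4-methylcyclohepta-2,4,6-trien-1-one, via hydroxy dienone 9 (not isolated)
Conditions: SmI2 (2.2 equiv), THF/MeOH, −78 °C; then camphorsulfonic acid (0.2 equiv), 4 Å molecular sieves, CH2Cl2, rt
Reagents that add atoms: none
Why: divalent samarium reduces the ketone to a ketyl that expels the α-alkoxy C1–O8 bond (reductive opening of an α-alkoxy ketone) and the acid then ionises the tertiary doubly allylic alcohol and removes a C7 proton, a 1,4-dehydration driven by formation of the aromatic tropone, which also erases both former bridgehead stereocentres.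

Step 7
Reactants: 11 methacrolein; 12 (trimethylsilyl)acetylene
Product: 13 (R)-2-methyl-5-(trimethylsilyl)pent-1-en-4-yn-3-ol
Conditions: Me2Zn (3 equiv), ProPhenol ligand (10 mol%, the enantiomer that gives the R carbinol), Ph3PO (20 mol%), toluene, 4 °C; dilute HCl work-up
Reagents that add atoms: none
Why: zinc–ProPhenol-catalysed asymmetric alkynylation of an α,β-unsaturated aldehyde, in which the chiral dinuclear zinc alkoxide binds the aldehyde and the alkynylzinc and delivers the alkyne to one carbonyl face, sets the carbinol stereocentre by catalyst control.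

Step 8
Reactants: 13 (R)-2-methyl-5-(trimethylsilyl)pent-1-en-4-yn-3-ol
Product: 14 (R)-2-methylpent-1-en-4-yn-3-ol
Conditions: K2CO3 (0.2 equiv), MeOH, 0 °C
Reagents that add atoms: none
Why: carbonate-catalysed methanolysis of the alkynyl C–Si bond (protodesilylation) leaves the carbinol centre and the alkene untouched.

Step 9
Reactants: 15 acrolein; 12 (trimethylsilyl)acetylene
Product: 16 (R)-5-(trimethylsilyl)pent-1-en-4-yn-3-ol
Conditions: Me2Zn (3 equiv), ProPhenol ligand (10 mol%, same enantiomer as in step 7), Ph3PO (20 mol%), toluene, 4 °C; dilute HCl work-up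
Reagents that add atoms: none
Why: the same catalytic asymmetric alkynylation as in step 7, with the same ligand enantiomer because the alkenyl, alkynyl and hydroxyl groups are arranged in the same sense, sets the second carbinol stereocentre.

Step 10
Reactants: 16 (R)-5-(trimethylsilyl)pent-1-en-4-yn-3-ol
Product: 17 (R)-5-bromopent-1-en-4-yn-3-ol
Conditions: NBS (1.1 equiv), AgNO3 (0.1 equiv), acetone, rt, dark; aqueous work-up
Reagents that add atoms: N-bromosuccinimide, O=C1CCC(=O)N1Br
Why: silver-catalysed bromodesilylation, in which a silver acetylide formed by silicon-to-silver exchange is brominated by NBS, converts the alkynylsilane directly into the 1-bromoalkyne without involving the carbinol centre.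

Step 11
Reactants: 14 (R)-2-methylpent-1-en-4-yn-3-ol; 17 (R)-5-bromopent-1-en-4-yn-3-ol
Product: 18 (3R,8R)-2-methyldeca-1,9-diene-4,6-diyne-3,8-diol
Conditions: CuCl (5 mol%), NH2OH·HCl (0.2 equiv), n-BuNH2 (30% aq.), MeOH, 0 °C
Reagents that add atoms: none
Why: Cadiot–Chodkiewicz coupling of the copper acetylide of 14 with bromoalkyne 17 gives the unsymmetrical 1,3-diyne, tolerates free propargylic alcohols and touches neither stereocentre, hydroxylamine keeping copper monovalent.

Step 12
Reactants: 18 (3R,8R)-2-methyldeca-1,9-diene-4,6-diyne-3,8-diol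
Product: 19 (3S,4E,6E,8R)-2-methyldeca-1,4,6,9-tetraene-3,8-diol
Conditions: NaAlH2(OCH2CH2OMe)2 (4 equiv), THF, 0 °C to rt; aq. KNaC4H4O6 work-up
Reagents that add atoms: none
Why: hydroxyl-directed trans-hydroalumination of both propargylic triple bonds (each alkoxyaluminate delivers hydride to the distal alkyne carbon and the vinylalane is protonated on work-up) gives the E,E-diene, while the isolated alkenes and the carbinol centres are untouched and the C3 descriptor becomes S only through a change of CIP priorities.

Step 13
Reactants: 19 (3S,4E,6E,8R)-2-methyldeca-1,4,6,9-tetraene-3,8-diol; 10 5-bromo-2,6-diethoxy-4-methylcyclohepta-2,4,6-trien-1-one (first of two molecules, for the methyl-bearing half)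
Product: 22 (2R,3R)-7-ethoxy-2-[(1E,3E)-4-[(2R)-7-ethoxy-5-methyl-8-oxo-2,3,4,8-tetrahydrocyclohepta[b]pyran-2-yl]buta-1,3-dien-1-yl]-3,5-dimethyl-3,4-dihydrocyclohepta[b]pyran-8(2H)-one, via bis-borane 20 (not isolated), via seco-diol 21 (not isolated)
Conditions: 9-borabicyclo[3.3.1]nonane dimer (2.3 equiv), THF, 0 °C to rt; degassed H2O; then 10 (2.2 equiv in all, two molecules being consumed per molecule of 19), Pd(dppf)Cl2 (10 mol%), AsPh3 (10 mol%), Cs2CO3 (6 equiv), DMF, 45 °C then 80 °C
Reagents that add atoms: 5-bromo-2,6-diethoxy-4-methylcyclohepta-2,4,6-trien-1-one (second molecule of 10 for the other half), O=C1C=C(OCC)C(Br)=C(C)C=C1OCC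
Why: Proposed new method: a twofold one-pot hydroboration/B-alkyl Suzuki–Miyaura coupling/alkoxide addition–elimination on a 5-bromo-6-alkoxytropone has not been described, but each event is ordinary: 9-BBN adds only to the two terminal alkenes of 19 (the internal conjugated diene is much slower, the hydroxyls become O-borinates), zerovalent palladium inserts into the C5–Br bond of each of the two molecules of 10, the hydroxy-ate complex of each primary alkylborane transmetalates and reductive elimination makes the CH2–C5 bond. Each secondary alkoxide freed by hydrolysis of its borinate then adds to the neighbouring C6, the ethoxy-bearing β-carbon of the tropone enone, and expels ethoxide, which makes the O–C6 bond. The closest known reactions are the B-alkyl Suzuki–Miyaura coupling of alkenyl and aryl bromides (halotropones are known to couple with arylboron reagents) and alkoxide exchange at β-alkoxy enones and alkoxytropones (vinylogous transesterification, SNAr-like). Each dihydropyran ring closes by 6-exo-trig attack of oxygen on C6 followed by loss of ethoxide, the C–C bond having been made first. The only new stereocentre, the methyl-bearing carbon of the left ring, is set in the hydroboration under control of the adjacent carbinol centre (A1,3-strain model for 9-BBN and 1,1-disubstituted allylic alcohols, anti product, which becomes trans in the ring), while the two carbinol centres keep their C–O bonds and configuration. The step needs bromide-over-ethoxide chemoselectivity at palladium and carbon-at-C5/oxygen-at-C6 regiochemistry, and both are built into 10: the only C–Br bond is at C5, the only leaving group within reach of the tethered alkoxide is the ethoxide on C6, and the other neighbour, C4, carries methyl.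

Step 14
Reactants: 22 the bis(ethyl ether) from step 13
Product: 23 (2R,3R)-8-hydroxy-2-[(1E,3E)-4-[(2R)-8-hydroxy-5-methyl-7-oxo-2,3,4,7-tetrahydrocyclohepta[b]pyran-2-yl]buta-1,3-dien-1-yl]-3,5-dimethyl-3,4-dihydrocyclohepta[b]pyran-7(2H)-one (target)
Conditions: NaOH (1 M aq., 6 equiv), THF, 40 °C; then 1 M HCl to pH 4
Reagents that add atoms: sodium hydroxide, [Na+].[OH-]
Why: saponification of the two tropolone ethyl ethers by addition–elimination, hydroxide adding at the ethoxy-bearing C7 (the ring carbon α to the carbonyl, the most electrophilic position of a 2-alkoxytropone) and expelling ethoxide, whereas the pyran oxygen sits on the less electrophilic and fully substituted C9a and the tropolonate formed is inert to further attack; no stereocentre is involved.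

**Compound list**
1 | allomaltol (5-hydroxy-2-methyl-4H-pyran-4-one) | Cc1cc(=O)c(O)co1 | starting material
2 | 4-ethoxy-5-hydroxy-2-methylpyrylium trifluoromethanesulfonate | Cc1cc(OCC)c(O)c[o+]1.[O-]S(=O)(=O)C(F)(F)F | intermediate
3 | ethoxyacetylene (ethoxyethyne) | C#COCC | starting material
4 | allyl 3-ethoxyprop-2-ynoate | CCOC#CC(=O)OCC=C | intermediate
5 | 4-ethoxy-6-methylpyrylium-3-olate (oxidopyrylium ylide) | Cc1cc(OCC)c([O-])c[o+]1 | intermediate
6 | allyl 3,7-diethoxy-5-methyl-2-oxo-8-oxabicyclo[3.2.1]octa-3,6-diene-6-carboxylate (racemic) | O=C1C(OCC)=CC2(C)C(C(=O)OCC=C)=C(OCC)C1O2 | intermediate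
7 | 3,7-diethoxy-5-methyl-2-oxo-8-oxabicyclo[3.2.1]octa-3,6-diene-6-carboxylic acid (racemic) | O=C1C(OCC)=CC2(C)C(C(=O)O)=C(OCC)C1O2 | intermediate
8 | 6-bromo-3,7-diethoxy-5-methyl-8-oxabicyclo[3.2.1]octa-3,6-dien-2-one (racemic) | O=C1C(OCC)=CC2(C)C(Br)=C(OCC)C1O2 | intermediate
9 | 5-bromo-2,6-diethoxy-4-hydroxy-4-methylcyclohepta-2,5-dien-1-one (racemic) | O=C1CC(OCC)=C(Br)C(C)(O)C=C1OCC | intermediate
10 | 5-bromo-2,6-diethoxy-4-methylcyclohepta-2,4,6-trien-1-one | O=C1C=C(OCC)C(Br)=C(C)C=C1OCC | intermediate
11 | methacrolein | CC(=C)C=O | starting material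
12 | (trimethylsilyl)acetylene | C#C[Si](C)(C)C | starting material
13 | (R)-2-methyl-5-(trimethylsilyl)pent-1-en-4-yn-3-ol | C=C(C)[C@@H](O)C#C[Si](C)(C)C | intermediate
14 | (R)-2-methylpent-1-en-4-yn-3-ol | C=C(C)[C@@H](O)C#C | intermediate
15 | acrolein | C=CC=O | starting material
16 | (R)-5-(trimethylsilyl)pent-1-en-4-yn-3-ol | C[Si](C)(C)C#C[C@H](O)C=C | intermediate
17 | (R)-5-bromopent-1-en-4-yn-3-ol | BrC#C[C@H](O)C=C | intermediate
18 | (3R,8R)-2-methyldeca-1,9-diene-4,6-diyne-3,8-diol | C=C(C)[C@@H](O)C#CC#C[C@H](O)C=C | intermediate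
19 | (3S,4E,6E,8R)-2-methyldeca-1,4,6,9-tetraene-3,8-diol | C=C(C)[C@@H](O)/C=C/C=C/[C@H](O)C=C | intermediate
20 | bis-borane: (2R,3R,4E,6E,8R)-2-methyldeca-4,6-diene carrying 9-BBN on C1 and C10 and O-(9-BBN) borinates on the C3 and C8 oxygens | C1CCC2CCCC1B2C[C@@H](C)[C@@H](OB1C2CCCC1CCC2)/C=C/C=C/[C@H](OB1C2CCCC1CCC2)CCB1C2CCCC1CCC2 | intermediate
21 | seco-diol: 5,5'-[(2R,3R,4E,6E,8R)-3,8-dihydroxy-2-methyldeca-4,6-diene-1,10-diyl]bis(2,6-diethoxy-4-methylcyclohepta-2,4,6-trien-1-one) | O=C1C=C(OCC)C(C[C@@H](C)[C@@H](O)/C=C/C=C/[C@H](O)CCC2=C(C)C=C(OCC)C(=O)C=C2OCC)=C(C)C=C1OCC | intermediate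
22 | (2R,3R)-7-ethoxy-2-[(1E,3E)-4-[(2R)-7-ethoxy-5-methyl-8-oxo-2,3,4,8-tetrahydrocyclohepta[b]pyran-2-yl]buta-1,3-dien-1-yl]-3,5-dimethyl-3,4-dihydrocyclohepta[b]pyran-8(2H)-one | O=C1C=C2O[C@@H](/C=C/C=C/[C@H]3CCC4=C(C)C=C(OCC)C(=O)C=C4O3)[C@H](C)CC2=C(C)C=C1OCC | intermediate
23 | (2R,3R)-8-hydroxy-2-[(1E,3E)-4-[(2R)-8-hydroxy-5-methyl-7-oxo-2,3,4,7-tetrahydrocyclohepta[b]pyran-2-yl]buta-1,3-dien-1-yl]-3,5-dimethyl-3,4-dihydrocyclohepta[b]pyran-7(2H)-one | Cc1cc(=O)c(O)cc2c1C[C@@H](C)[C@H](/C=C/C=C/[C@H]1CCc3c(C)cc(=O)c(O)cc3O1)O2 | target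

**Count and risks**
Total step count: 14. Longest linear sequence: 7 steps (1, 3, 4, 5, 6, 13, 14).

Steps most likely to fail:

1. Step 13.
- What may go wrong: the alkoxide addition–elimination at C6 may stall, since the β-position is the least electrophilic alkoxy-bearing carbon of a tropone. Carbonate and water may saponify the 2-ethoxy group first and make the ring anionic. Zerovalent palladium may ionise the dienylic C–O bonds once they exist. The anti selectivity of the hydroboration may erode.
- Fallback (from 19, back at 22): the two bond formations are separated and the oxygens masked. Silylation of 19 (Et3SiCl, imidazole, CH2Cl2) gives the bis(triethylsilyl) ether F1. Hydroboration with 9-BBN and twofold B-alkyl Suzuki–Miyaura coupling with two equivalents of 10 (Pd(dppf)Cl2, AsPh3, Cs2CO3, DMF/H2O, rt) give the doubly coupled bis(silyl ether) F2. Bu4NF in THF then releases diol 21, now isolated and free of palladium. Acid-catalysed vinylogous transetherification (pyridinium p-toluenesulfonate, toluene, 70 °C, 4 Å molecular sieves to take up ethanol) closes both rings to 22.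

2. Step 3.
- What may go wrong: the push–pull ynoate may add sluggishly or with the reversed orientation, which would put the ester on C7 and ethoxy on C6.
- Fallback (from 2, back at 6): orientation is handed to a propiolate whose ester alone directs. Allyl propiolate is brominated at the alkyne terminus (NBS, AgNO3 cat., acetone) to allyl 3-bromoprop-2-ynoate F3. Cycloaddition of the ylide from 2 with F3 under the conditions of step 3 gives allyl 7-bromo-3-ethoxy-5-methyl-2-oxo-8-oxabicyclo[3.2.1]octa-3,6-diene-6-carboxylate F4. Ethanol then replaces bromide at C7 by addition–elimination on the β-bromoacrylate (EtOH, Et3N, rt) and gives 6.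

3. Step 14.
- What may go wrong: hydroxide may attack C9a in competition and open a pyran ring, or the alkoxytropone may undergo base-induced ring contraction.
- Fallback (from 10, back at 23): no nucleophile has to touch the finished rings. 10 is transetherified with sodium 2-(trimethylsilyl)ethoxide (NaH, Me3SiCH2CH2OH, THF, 50 °C) to 5-bromo-4-methyl-2,6-bis[2-(trimethylsilyl)ethoxy]cyclohepta-2,4,6-trien-1-one F5. Two equivalents of F5 are taken through the protocol of step 13 with one equivalent of 19 to the bis[2-(trimethylsilyl)ethyl] ether F6, the group leaving from C6 then being 2-(trimethylsilyl)ethoxide. Bu4NF in THF at rt removes both silylethyl groups by fluoride-induced fragmentation and gives 23 after buffered work-up.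

Further compounds
F1 | step 13 | (3S,4E,6E,8R)-2-methyl-3,8-bis(triethylsilyloxy)deca-1,4,6,9-tetraene | C=C(C)[C@@H](O[Si](CC)(CC)CC)/C=C/C=C/[C@H](O[Si](CC)(CC)CC)C=C
F2 | step 13 | 5,5'-[(2R,3R,4E,6E,8R)-2-methyl-3,8-bis(triethylsilyloxy)deca-4,6-diene-1,10-diyl]bis(2,6-diethoxy-4-methylcyclohepta-2,4,6-trien-1-one) | O=C1C=C(OCC)C(C[C@@H](C)[C@@H](O[Si](CC)(CC)CC)/C=C/C=C/[C@H](O[Si](CC)(CC)CC)CCC2=C(C)C=C(OCC)C(=O)C=C2OCC)=C(C)C=C1OCC
F3 | step 3 | allyl 3-bromoprop-2-ynoate | C=CCOC(=O)C#CBr
F4 | step 3 | allyl 7-bromo-3-ethoxy-5-methyl-2-oxo-8-oxabicyclo[3.2.1]octa-3,6-diene-6-carboxylate (racemic) | O=C1C(OCC)=CC2(C)C(C(=O)OCC=C)=C(Br)C1O2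
F5 | step 14 | 5-bromo-4-methyl-2,6-bis[2-(trimethylsilyl)ethoxy]cyclohepta-2,4,6-trien-1-one | O=C1C=C(OCC[Si](C)(C)C)C(Br)=C(C)C=C1OCC[Si](C)(C)C
F6 | step 14 | bis[2-(trimethylsilyl)ethyl] ether corresponding to 22 (both 7-ethoxy groups replaced by 7-[2-(trimethylsilyl)ethoxy]) | O=C1C=C2O[C@@H](/C=C/C=C/[C@H]3CCC4=C(C)C=C(OCC[Si](C)(C)C)C(=O)C=C4O3)[C@H](C)CC2=C(C)C=C1OCC[Si](C)(C)C
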